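5 questions stand below, and the first, which set-up ends highest, divides two chemists who have seen the same 4 runs.

| flask | starting complex | incoming ligand | leaving ligand | remark | time |
|---|---|---|---|---|---|
| cedar | 0.050 M | 3 equiv | 5 equiv | run made earlier |  |
| maple | 0.050 M | 3 equiv | 2.5 equiv | run made earlier |  |
| alder | 0.050 M | 3 equiv | 10 equiv | run made earlier |  |
| larch | 0.050 M | 6 equiv | 5 equiv | run made earlier |  |
| dusk | 0.050 M (fed, over 20.0 h) | 3.00 equiv | 5.00 equiv | all but starting complex at the start; starting complex goes in evenly over 20.0 h, the run ends at 40 h | 40 h |
| autumn | 0.050 M | 3.00 equiv | 5.00 equiv | plug flow through a tube for 40 h, no back-mixing | 40 h |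
| noon | 0.050 M | 3.00 equiv | 5.00 equiv | a closed flask charged with all of it at once and left for 40 h | 40 h |
| summer | 0.050 M | 3.00 equiv | 5.00 equiv | one stirred flow tank at steady state, fed with the mixture as stated, mean residence time 40 h |  |

| run | time / h | complex with one exchanged / % |
|---|---|---|
| cedar | 3.00 | 35.2 |
| cedar | 5.00 | 45.9 |
| cedar | 8.00 | 52.3 |
| cedar | 12.0 | 54.2 |
| cedar | 15.0 | 53.9 |
| cedar | 25.0 | 49.6 |
| cedar | 40.0 | 44.1 |
| maple | 3.00 | 38.8 |
| maple | 5.00 | 49.6 |
| maple | 8.00 | 61.0 |
| maple | 12.0 | 64.6 |
| maple | 15.0 | 65.5 |
| maple | 25.0 | 63.5 |
| maple | 40.0 | 59.0 |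
| alder | 2.00 | 25.1 |
| alder | 6.00 | 38.5 |
| alder | 12.0 | 39.2 |
| alder | 15.0 | 37.6 |
| alder | 25.0 | 32.0 |
| alder | 30.0 | 30.1 |
| alder | 40.0 | 26.4 |
| larch | 8.00 | 67.9 |
| larch | 15.0 | 63.1 |
| larch | 25.0 | 56.5 |
| larch | 30.0 | 51.6 |
| larch | 40.0 | 45.4 |

(each reading ± 0.5 percentage points)

- the stated concentrations are those of everything mixed, before any reaction; amounts are the same in each set-up
- the feed brings no volume worth counting
- the earlier runs were made in a closed, stirred flask

1. the set-up with the highest amount of complex with one exchanged at the outlet or at the end, in percent of the starting complex put in ("none" if the first two lie within 2 percentage points) (dusk / autumn / noon / summer / none)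
2. amount of complex with one exchanged at the outlet or at the end, in percent of the starting complex put in, dusk
3. amount of complex with one exchanged at the outlet or at the end, in percent of the starting complex put in, autumn
4. amount of complex with one exchanged at the outlet or at the end, in percent of the starting complex put in, noon
5. amount of complex with one exchanged at the outlet or at the end, in percent of the starting complex put in, summer

Both start from the balance of the starting complex, the limiting reagent, charged at one equivalent against 3.00 equiv of incoming and 5.00 equiv of leaving ligand.

The first chemist sees a split. Each portion of starting complex either exchanges or is lost from the reading, and the odds follow [incoming ligand]/[leaving ligand]. Maple and larch, both at a ratio of 1.20 with different amounts, give highest readings of 65.5% and 67.9%. Her split factor (a selectivity factor) is the highest reading over the rest of the complex, divided by that ratio. Cedar, at 54.2% and a ratio of 0.600, gives 1.97. Feeding the complex into the ligands leaves the ratio as charged, so she expects the same split in dusk as in noon, and she answers "none", with both near the cedar reading of 44.1%.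

The second chemist sees age. Cedar falls from 54.2% to 44.1% after its highest reading, and the contents of dusk are on average 10.0 h younger at the end. By his own slope, that is worth 3.6 percentage points.

The forecast sides with him, “so less is lost”: dusk best, at 47% (45.5% to 48.5%), autumn 44.1%, noon 44.1%, summer 39%.

    starting complex + incoming ligand ⇌ leaving ligand + complex with one exchanged (K = 42.0, k = 1.30 L mol⁻¹ h⁻¹)
    complex with one exchanged + incoming ligand ⇌ leaving ligand + complex with two exchanged (K = 46.0, k = 0.0430 L mol⁻¹ h⁻¹)
    leaving ligand + starting complex → side product (k = 0.430 L mol⁻¹ h⁻¹)

The flask gives 48.0% for dusk, 44.3% for autumn, 44.3% for noon and 39.8% for summer, so dusk ends highest, 3.7 points above noon, which is more than the margin of 2 points. Her equality of dusk and noon holds ten times later, with dusk at 3.38% and noon at 3.20%. The split factor still reads the side product: the share 1/(1 + factor × ratio) is 45.8% for autumn, which holds 44.5%. Autumn's neighbour, with 1.80 equiv of incoming ligand, has a ratio of 0.360, which gives 58.5%; that flask holds 57.0% side product and 37.1% complex with one exchanged.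

Readings and results are calculated for an exercise; the scatter is artificial.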